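A direct plan would alkylate the dianion of diethyl (S)-malate with a benzyl-protected syringyl bromide and store the carbinol centre in the pivalaldehyde-derived dioxolanone acid A1.
An aldol addition of A1 to silyl-protected syringaldehyde would make C8' quaternary, and LiAlH4 would then give the tetraol A2 as a mixture of carbinol epimers.
Acid would close the first oxolane of A2 at the benzylic carbinol, hydrogenolysis would free one phenol to give the monophenol A3 and Ag2O would turn A3 into the p-quinone methide A4 for a closing 1,6-addition before desilylation.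
First weak point: ester hydrolysis, acetalisation, hydride reduction and two different phenol protecting groups would serve mainly to tell two identical aryl rings apart and would add little skeletal complexity.
Second weak point: the acid-induced closure of the first oxolane would pass through a benzylic cation next to a tertiary alcohol, so the aryl-bearing stereocentre would be left to equilibration and a pinacol shift could compete.
Third weak point: the Ag2O dehydrogenation and oxa-Michael closure would be run on the most advanced material, where chemoselective oxidation, tautomerisation of the quinone methide and the face of a reversible addition would all have to fall right.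

**Plan of the new route**
Numbering: C7–C8–C9 is the arm whose C8 carries H, C7'–C8'–C9' the arm whose C8' carries OH; ring A = C8', C7', O, C9, C8; ring B = C8, C7, O, C9', C8'.
Retrosynthesis: cut C8'–C7' (ring A) first, which turns the tertiary alcohol into the carbonyl of a ring B oxolan-3-one bearing a C9–O–C7'H2Ar ether; then cut O–C9' of ring B, then C7–C8, back to a protected syringyl alcohol and a four-carbon allyl donor (C9, C8, C8', C9').
Forward: an iridium-catalysed (hydroxymethyl)allylation sets C7 by catalysis and C8 with it; ring B closes by SN2 at the non-stereogenic C9'; ring A arises last, by a Norrish–Yang photocyclisation that makes the C8'–C7' bond, the tertiary alcohol and both remaining stereocentres at once.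
Enabling feature: C8' is a carbinol carbon bonded to C7', a benzylic carbon that is also α to the ring A oxygen; in the ring B ketone the C7'–H bonds lie δ to the carbonyl (O=C8'–C8–C9–O–C7'H2), so 1,6-hydrogen transfer gives a 1,5-biradical that can only close ring A.
The weak steps do not arise: both aryl rings carry the same benzyl ether, no ring is closed through a benzylic cation, and no phenol is oxidised at a late stage.

Key step: step 9

Abbreviation: Ar = 4-(benzyloxy)-3,5-dimethoxyphenyl.
Assumption: the sense of induction of the iridium catalyst in step 4 is taken by analogy with related carbonyl allylations; the SEGPHOS antipode written as (S) stands for the one that adds the allyl unit to the Si face of the transient aldehyde and so gives the 1S carbinol.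

**Step 1**
Reactants: 1 syringaldehyde
Product: 2 4-(benzyloxy)-3,5-dimethoxybenzaldehyde
Conditions: BnBr, K2CO3, DMF, 60 °C
Reagents that add atoms: benzyl bromide, BrCc1ccccc1
Why: Williamson ether synthesis on the acidic, hindered phenoxide; the benzyl ether should survive base, hydride, iridium catalysis, peracid and light above 300 nm and is the only protecting group of the route.

**Step 2**
Reactants: 2 4-(benzyloxy)-3,5-dimethoxybenzaldehyde
Product: 3 [4-(benzyloxy)-3,5-dimethoxyphenyl]methanol
Conditions: NaBH4, MeOH, 0 °C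
Reagents that add atoms: none
Why: Borohydride reduction of an aromatic aldehyde; alcohol 3 serves both as the C7 unit (step 4) and, after bromination, as the C7' unit (step 5).

**Step 3**
Reactants: 3 [4-(benzyloxy)-3,5-dimethoxyphenyl]methanol (part of the material)
Product: 4 2-(benzyloxy)-5-(bromomethyl)-1,3-dimethoxybenzene
Conditions: PBr3 (0.4 equiv), Et2O, 0 °C
Reagents that add atoms: phosphorus tribromide, BrP(Br)Br
Why: Bromide substitution of a primary benzylic alcohol through its phosphite ester, standard for alkoxybenzyl alcohols; the bromide would be used without storage.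

**Step 4**
Reactants: 3 [4-(benzyloxy)-3,5-dimethoxyphenyl]methanol; 5 4-ethenyl-1,3-dioxolan-2-one (vinyl ethylene carbonate, racemic)
Product: 6 (1S,2R)-1-Ar-2-ethenylpropane-1,3-diol (anti), via aldehyde 2 (not isolated)
Conditions: [Ir(cod)Cl]2 (2.5 mol %), (S)-SEGPHOS (5 mol %), 4-cyano-3-nitrobenzoic acid (10 mol %), K3PO4 (5 mol %), THF, 90 °C, sealed tube
Reagents that add atoms: none
Why: Iridium-catalysed transfer-hydrogenative carbonyl (hydroxymethyl)allylation from the alcohol oxidation level: the cyclometalated iridium benzoate dehydrogenates 3 to aldehyde 2, ionises carbonate 5 with loss of CO2 to a (hydroxymethyl)allyl iridium species and adds it through a closed chair transition state, which should give the anti diastereomer and, under ligand control, the 1S carbinol (C7), with C8 following as 2R.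

**Step 5**
Reactants: 6 (1S,2R)-1-Ar-2-ethenylpropane-1,3-diol; 4 2-(benzyloxy)-5-(bromomethyl)-1,3-dimethoxybenzene
Product: 8 (1S,2R)-1-Ar-2-{[(Ar)methoxy]methyl}but-3-en-1-ol, via stannylene acetal 7 (not isolated)
Conditions: Bu2SnO (1.05 equiv), toluene, reflux, Dean–Stark; then 4 (1.1 equiv), Bu4NI (0.2 equiv), toluene, 80 °C
Reagents that add atoms: dibutyltin oxide, CCCC[Sn](=O)CCCC (its atoms remain only in intermediate 7)
Why: Stannylene-acetal-directed O-alkylation of a 1,3-diol; the six-membered stannylene activates the primary oxygen selectively, so the secondary benzylic hydroxyl at C7 stays free for the ring closure.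

**Step 6**
Reactants: 8 (1S,2R)-1-Ar-2-{[(Ar)methoxy]methyl}but-3-en-1-ol
Product: 9 (1S,2R)-1-Ar-3-[(Ar)methoxy]-2-(oxiran-2-yl)propan-1-ol (both epimers at the oxirane carbon C8')
Conditions: mCPBA (1.3 equiv), NaHCO3, CH2Cl2, 0 °C → rt
Reagents that add atoms: 3-chloroperoxybenzoic acid, OOC(=O)c1cccc(Cl)c1
Why: Prilezhaev epoxidation of the only C=C bond; the configuration of the new centre C8' does not matter because it becomes a carbonyl in step 8, and bicarbonate keeps the benzylic alcohol and the epoxide away from acid.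

**Step 7**
Reactants: 9 (1S,2R)-1-Ar-3-[(Ar)methoxy]-2-(oxiran-2-yl)propan-1-ol
Product: 11 (4S,5S)-5-Ar-4-{[(Ar)methoxy]methyl}oxolan-3-ol (both C3 epimers), via iodohydrin 10 (not isolated)
Conditions: MgI2 (0.5 equiv), THF, 0 °C → 45 °C
Reagents that add atoms: magnesium iodide, [Mg+2].[I-].[I-] (iodine remains only in intermediate 10)
Why: Halide-relayed isomerisation of a 3,4-epoxy alcohol to a 3-hydroxyoxolane: iodide opens the terminal epoxide at C9' and the C7 hydroxyl displaces the primary iodide in a 5-exo-tet Williamson closure, so ring B forms at a non-stereogenic carbon with C7 and C8 untouched and without the oxetane that direct base-induced opening could give.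

**Step 8**
Reactants: 11 (4S,5S)-5-Ar-4-{[(Ar)methoxy]methyl}oxolan-3-ol
Product: 12 (4R,5S)-5-Ar-4-{[(Ar)methoxy]methyl}oxolan-3-one
Conditions: Dess–Martin periodinane (1.3 equiv), NaHCO3, CH2Cl2, 0 °C → rt
Reagents that add atoms: none
Why: Dess–Martin oxidation of a secondary alcohol under buffered, non-basic conditions that should spare the β-alkoxy ketone from elimination; both C8' epimers converge on one ketone, and C8, now α to the carbonyl, rests in the thermodynamically preferred trans relation to the C7 aryl group.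

**Step 9**
Reactants: 12 (4R,5S)-5-Ar-4-{[(Ar)methoxy]methyl}oxolan-3-one
Product: 14 (7S,8R,7'R,8'S)-4,4'-di-O-benzyl-8'-hydroxysyringaresinol, via 1,5-biradical 13 (not isolated)
Conditions: hν (medium-pressure Hg lamp, Pyrex filter, λ > 300 nm), degassed benzene (0.01 M), 15 °C
Reagents that add atoms: none
Why: Norrish–Yang photocyclisation by δ-hydrogen abstraction: n,π* excitation of the C8' carbonyl, 1,6-hydrogen transfer from C7' through a seven-membered transition state to the 1,5-biradical 13 (hydroxy-substituted radical at C8', benzylic α-oxygenated radical at C7'), then radical recombination to the C8'–C7' bond. The closest known reaction type is the photocyclisation of β-alkoxy ketones to oxolan-3-ols, including 4-(benzyloxymethyl)oxolan-3-ones that give 1-hydroxy-3,7-dioxabicyclo[3.3.0]octanes. Ring A (C8', C7', O, C9, C8) closes by intramolecular combination of the two radical centres, a five-membered C–C closure, and a 1,5-biradical has no fragmentation channel of the kind open to 1,4-biradicals, so it can only cyclise or return to 12. C8' is controlled by the tether: the C9–O–C7' arm sits on the face of ring B opposite to the C7 aryl group and can reach C8' only from that face, so the ring fusion is cis and the hydroxyl ends anti to C9 (8'S); C7' is controlled in the closing transition state, where the aryl group should turn to the convex face, syn to the small hydroxyl and away from C9'H2 of ring B (7'R), a preference expected in a solvent that does not hydrogen-bond to the hydroxyl. The step needs hydrogen abstraction to outrun Norrish α-cleavage of the ring ketone and to be site-selective: the doubly activated C7'–H bonds are the only abstractable hydrogens within reach of the carbonyl oxygen, the CH2 groups of the phenol benzyl ethers are too remote, and light above 300 nm addresses only the carbonyl chromophore.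

**Step 10**
Reactants: 14 (7S,8R,7'R,8'S)-4,4'-di-O-benzyl-8'-hydroxysyringaresinol
Product: 15 8-hydroxysyringaresinol
Conditions: H2 (1 atm), 10% Pd/C, EtOAc, rt, stopped when 14 is consumed
Reagents that add atoms: none
Why: Catalytic hydrogenolysis of two aryl benzyl ethers, which in a neutral aprotic solvent should be much faster than cleavage of the benzylic C7–O and C7'–O bonds of the furofuran; no acid is present, so the acid-labile benzylic centres should keep their configuration.

**Compound list**
1 | 4-hydroxy-3,5-dimethoxybenzaldehyde (syringaldehyde) | COc1cc(C=O)cc(OC)c1O | starting material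
2 | 4-(benzyloxy)-3,5-dimethoxybenzaldehyde | COc1cc(C=O)cc(OC)c1OCc1ccccc1 | intermediate
3 | [4-(benzyloxy)-3,5-dimethoxyphenyl]methanol | COc1cc(CO)cc(OC)c1OCc1ccccc1 | intermediate
4 | 2-(benzyloxy)-5-(bromomethyl)-1,3-dimethoxybenzene | COc1cc(CBr)cc(OC)c1OCc1ccccc1 | intermediate
5 | 4-ethenyl-1,3-dioxolan-2-one (racemic) | C=CC1COC(=O)O1 | starting material
6 | (1S,2R)-1-[4-(benzyloxy)-3,5-dimethoxyphenyl]-2-ethenylpropane-1,3-diol | OC[C@@H](C=C)[C@H](O)c1cc(OC)c(OCc2ccccc2)c(OC)c1 | intermediate
7 | (4S,5R)-4-[4-(benzyloxy)-3,5-dimethoxyphenyl]-2,2-dibutyl-5-ethenyl-1,3,2-dioxastanninane | CCCC[Sn]1(CCCC)OC[C@@H](C=C)[C@@H](c2cc(OC)c(OCc3ccccc3)c(OC)c2)O1 | intermediate (not isolated)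
8 | (1S,2R)-1-[4-(benzyloxy)-3,5-dimethoxyphenyl]-2-({[4-(benzyloxy)-3,5-dimethoxyphenyl]methoxy}methyl)but-3-en-1-ol | COc1cc(COC[C@@H](C=C)[C@H](O)c2cc(OC)c(OCc3ccccc3)c(OC)c2)cc(OC)c1OCc1ccccc1 | intermediate
9 | (1S,2R)-1-[4-(benzyloxy)-3,5-dimethoxyphenyl]-3-{[4-(benzyloxy)-3,5-dimethoxyphenyl]methoxy}-2-(oxiran-2-yl)propan-1-ol (oxirane epimers) | COc1cc(COC[C@@H](C2CO2)[C@H](O)c2cc(OC)c(OCc3ccccc3)c(OC)c2)cc(OC)c1OCc1ccccc1 | intermediate
10 | (1S,2R)-1-[4-(benzyloxy)-3,5-dimethoxyphenyl]-2-({[4-(benzyloxy)-3,5-dimethoxyphenyl]methoxy}methyl)-4-iodobutane-1,3-diol (C3 epimers; present as its magnesium alkoxide) | COc1cc(COC[C@@H](C(O)CI)[C@H](O)c2cc(OC)c(OCc3ccccc3)c(OC)c2)cc(OC)c1OCc1ccccc1 | intermediate (not isolated)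
11 | (4S,5S)-5-[4-(benzyloxy)-3,5-dimethoxyphenyl]-4-({[4-(benzyloxy)-3,5-dimethoxyphenyl]methoxy}methyl)oxolan-3-ol (C3 epimers) | COc1cc(COC[C@H]2C(O)CO[C@@H]2c2cc(OC)c(OCc3ccccc3)c(OC)c2)cc(OC)c1OCc1ccccc1 | intermediate
12 | (4R,5S)-5-[4-(benzyloxy)-3,5-dimethoxyphenyl]-4-({[4-(benzyloxy)-3,5-dimethoxyphenyl]methoxy}methyl)oxolan-3-one | COc1cc(COC[C@H]2C(=O)CO[C@@H]2c2cc(OC)c(OCc3ccccc3)c(OC)c2)cc(OC)c1OCc1ccccc1 | intermediate
13 | 1,5-biradical of 12: 3-hydroxyoxolan-3-yl radical centre at C8' and α-alkoxybenzyl radical centre at C7', C7 and C8 as in 12 | COc1cc([CH]OC[C@H]2[C](O)CO[C@@H]2c2cc(OC)c(OCc3ccccc3)c(OC)c2)cc(OC)c1OCc1ccccc1 | intermediate (not isolated)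
14 | (7S,8R,7'R,8'S)-4,4'-di-O-benzyl-8'-hydroxysyringaresinol, i.e. (1S,3aS,4R,6aR)-1,4-bis[4-(benzyloxy)-3,5-dimethoxyphenyl]tetrahydro-1H,3H-furo[3,4-c]furan-3a(4H)-ol | COc1cc([C@H]2OC[C@]3(O)[C@@H](c4cc(OC)c(OCc5ccccc5)c(OC)c4)OC[C@H]23)cc(OC)c1OCc1ccccc1 | intermediate
15 | 8-hydroxysyringaresinol, (1S,3aS,4R,6aR)-1,4-bis(4-hydroxy-3,5-dimethoxyphenyl)tetrahydro-1H,3H-furo[3,4-c]furan-3a(4H)-ol | COc1cc([C@H]2OC[C@]3(O)[C@@H](c4cc(OC)c(O)c(OC)c4)OC[C@H]23)cc(OC)c1O | target

**Count**
Total steps: 10. Longest linear sequence: 9 steps (steps 1, 2, 4, 5, 6, 7, 8, 9, 10 from syringaldehyde); step 3 is a one-step branch.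

**Steps most likely to fail**

1. Step 9. What may go wrong: α-cleavage of the excited oxolanone (ring opening, decarbonylation) or charge-transfer quenching by the electron-rich arenes may outrun the 1,6-hydrogen transfer, and the biradical may close with poor face selectivity at C7'. Fallback (ring A through a C–O closure in the ground state): setting out from 12, Wittig olefination with the ylide of {[4-(benzyloxy)-3,5-dimethoxyphenyl]methyl}triphenylphosphonium bromide F1 (from 4 and PPh3; KHMDS, THF, −78 °C → rt) would give the benzylidene oxolane F2. OsO4 (cat.), NMO, acetone–H2O should then dihydroxylate F2 from the face opposite to the C8 substituent and give diol F3 with the required configuration at C8'. CSA (cat.) in wet CH2Cl2 would ionise the benzylic C7' carbinol; the C9 ether oxygen would close ring A and shed its arylmethyl group (debenzylative cycloetherification), and the route is rejoined at 14.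

2. Step 4. What may go wrong: slow dehydrogenation of the electron-rich benzylic alcohol, reversible or poorly face-selective addition, or further dehydrogenation of the primary alcohol of the product may erode conversion and enantiomeric purity. Fallback (stoichiometric allylboron reagent under chiral Brønsted acid catalysis): setting out from 2, allylboration with tert-butyldimethyl{[(2E)-4-(4,4,5,5-tetramethyl-1,3,2-dioxaborolan-2-yl)but-2-en-1-yl]oxy}silane F4 (from the (E)-allylic acetate and B2pin2) and the TRIP phosphoric acid antipode that directs Si-face attack (written as (S)-TRIP, 5 mol %, toluene, −30 °C) should give, through a chair transition state, the anti silyl ether F5. TBAF in THF would then return the route to 6.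

3. Step 7. What may go wrong: the C9 ether oxygen may compete with the C7 hydroxyl for the primary iodide (with loss of its arylmethyl group), or an oxetane may form by attack at the inner epoxide carbon. Fallback (ring B closed before the ether oxygen is a free nucleophile): setting out from 6, TBSCl and imidazole would silylate the primary hydroxyl to the silyl ether F5. mCPBA would give the epoxide F6, and MgI2 in THF the oxolanol F7, whose bulky silyl ether does not take part. TBAF would free the diol F8, and stannylene-directed alkylation of its primary hydroxyl with 4 (Bu2SnO; then 4, Bu4NI, toluene, 80 °C) would rejoin the route at 11.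

**Further compounds**
F1 | step 9 | {[4-(benzyloxy)-3,5-dimethoxyphenyl]methyl}triphenylphosphonium bromide | COc1cc(C[P+](c2ccccc2)(c2ccccc2)c2ccccc2)cc(OC)c1OCc1ccccc1.[Br-]
F2 | step 9 | (2S,3R)-2-[4-(benzyloxy)-3,5-dimethoxyphenyl]-4-{[4-(benzyloxy)-3,5-dimethoxyphenyl]methylidene}-3-({[4-(benzyloxy)-3,5-dimethoxyphenyl]methoxy}methyl)oxolane (E/Z) | COc1cc(COC[C@H]2C(=Cc3cc(OC)c(OCc4ccccc4)c(OC)c3)CO[C@@H]2c2cc(OC)c(OCc3ccccc3)c(OC)c2)cc(OC)c1OCc1ccccc1
F3 | step 9 | (3S,4R,5S)-5-[4-(benzyloxy)-3,5-dimethoxyphenyl]-3-{[4-(benzyloxy)-3,5-dimethoxyphenyl](hydroxy)methyl}-4-({[4-(benzyloxy)-3,5-dimethoxyphenyl]methoxy}methyl)oxolan-3-ol (epimers at the exocyclic carbinol) | COc1cc(COC[C@H]2[C@@](O)(C(O)c3cc(OC)c(OCc4ccccc4)c(OC)c3)CO[C@@H]2c2cc(OC)c(OCc3ccccc3)c(OC)c2)cc(OC)c1OCc1ccccc1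
F4 | step 4 | tert-butyldimethyl{[(2E)-4-(4,4,5,5-tetramethyl-1,3,2-dioxaborolan-2-yl)but-2-en-1-yl]oxy}silane | CC(C)(C)[Si](C)(C)OC/C=C/CB1OC(C)(C)C(C)(C)O1
F5 | step 4 | (1S,2R)-1-[4-(benzyloxy)-3,5-dimethoxyphenyl]-2-({[tert-butyl(dimethyl)silyl]oxy}methyl)but-3-en-1-ol | CC(C)(C)[Si](C)(C)OC[C@@H](C=C)[C@H](O)c1cc(OC)c(OCc2ccccc2)c(OC)c1
F6 | step 7 | (1S,2R)-1-[4-(benzyloxy)-3,5-dimethoxyphenyl]-3-{[tert-butyl(dimethyl)silyl]oxy}-2-(oxiran-2-yl)propan-1-ol (oxirane epimers) | CC(C)(C)[Si](C)(C)OC[C@@H](C1CO1)[C@H](O)c1cc(OC)c(OCc2ccccc2)c(OC)c1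
F7 | step 7 | (4S,5S)-5-[4-(benzyloxy)-3,5-dimethoxyphenyl]-4-({[tert-butyl(dimethyl)silyl]oxy}methyl)oxolan-3-ol (C3 epimers) | CC(C)(C)[Si](C)(C)OC[C@H]1C(O)CO[C@@H]1c1cc(OC)c(OCc2ccccc2)c(OC)c1
F8 | step 7 | (4S,5S)-5-[4-(benzyloxy)-3,5-dimethoxyphenyl]-4-(hydroxymethyl)oxolan-3-ol (C3 epimers) | OC[C@H]1C(O)CO[C@@H]1c1cc(OC)c(OCc2ccccc2)c(OC)c1
A1 | direct plan | (2R)-3-[4-(benzyloxy)-3,5-dimethoxyphenyl]-2-[(2S,4S)-2-tert-butyl-5-oxo-1,3-dioxolan-4-yl]propanoic acid | CC(C)(C)[C@@H]1OC(=O)[C@@H](O1)[C@@H](Cc2cc(OC)c(OCc3ccccc3)c(OC)c2)C(O)=O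
A2 | direct plan | (2S,3S)-3-{[4-(benzyloxy)-3,5-dimethoxyphenyl]methyl}-2-{hydroxy[3,5-dimethoxy-4-(triisopropylsilyloxy)phenyl]methyl}butane-1,2,4-triol | OC[C@](O)(C(O)c1cc(OC)c(O[Si](C(C)C)(C(C)C)C(C)C)c(OC)c1)[C@H](CO)Cc1cc(OC)c(OCc2ccccc2)c(OC)c1
A3 | direct plan | (2R,3S,4S)-4-[(4-hydroxy-3,5-dimethoxyphenyl)methyl]-2-[3,5-dimethoxy-4-(triisopropylsilyloxy)phenyl]-3-(hydroxymethyl)oxolan-3-ol | OC[C@]1(O)[C@@H](c2cc(OC)c(O[Si](C(C)C)(C(C)C)C(C)C)c(OC)c2)OC[C@@H]1Cc1cc(OC)c(O)c(OC)c1
A4 | direct plan | p-quinone methide of A3, 4-(oxolan-3-ylmethylidene)-2,6-dimethoxycyclohexa-2,5-dien-1-one with the oxolane substituents of A3 | OC[C@]1(O)[C@@H](c2cc(OC)c(O[Si](C(C)C)(C(C)C)C(C)C)c(OC)c2)OC[C@@H]1C=C1C=C(OC)C(=O)C(OC)=C1
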